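The dihydrofuran ring is read as a rearranged oxetane. The chain hydroxyl O–CH2–C3–C2 becomes a four-membered ether when that oxygen, rather than O1 of ring A, is bonded to C2. C2 is the para-oxygenated benzylic carbon of the syringyl ring, so the strained C2–O bond can later be traded for C2–O1. One Paternò–Büchi photocycloaddition forms C2–C3 and CH2–O, closes the oxetane and creates both stereocentres. Its precursors are O-silylated syringaldehyde and a brominated ring A styrene whose phenol carries a camphanoyl group beside C3, the only stereocentre that survives the transposition. Acetylation, Heck coupling and methanolysis complete the stilbene.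

Key step: step 4

Numbering: benzofuran numbering of the target (O1, C2, C3, C3a to C7a) is used for all intermediates. Ring A is the benzo ring. Oxetane C2 and C3 are the later C2 and C3.

Assumption: the sense and size of the facial bias of the camphanoyl group cannot be predicted. Both enantiomers of camphanic chloride are available, and one calibration run settles the choice.

Step 1
Reactants: 1 syringaldehyde
Product: 2 3,5-dimethoxy-4-(triisopropylsilyloxy)benzaldehyde
Conditions: TIPSCl (1.2 equiv), imidazole (2.5 equiv), DMF, rt
Reagents that add atoms: triisopropylsilyl chloride, CC(C)[Si](Cl)(C(C)C)C(C)C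
Why: Silylation of an acidic phenol with a silyl chloride and imidazole is routine; the capped oxygen cannot quench the triplet state in step 4, and the bulky silyl group between two methoxy groups outlasts the carbonate stage of step 5, so that this oxygen is unmasked last.

Step 2
Reactants: 3 5-bromo-2-hydroxy-3-methoxybenzaldehyde
Product: 4 4-bromo-2-ethenyl-6-methoxyphenol
Conditions: MePPh3Br (2.5 equiv), KOtBu (2.4 equiv), THF, 0 °C to rt
Reagents that add atoms: methyltriphenylphosphonium bromide, C[P+](c1ccccc1)(c1ccccc1)c1ccccc1.[Br-]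
Why: Wittig methylenation with an extra equivalent of ylide to take up the phenolic proton is the standard way from salicylaldehydes to 2-vinylphenols, and the aryl bromide is inert to it.

Step 3
Reactants: 4 4-bromo-2-ethenyl-6-methoxyphenol
Product: 5 4-bromo-2-ethenyl-6-methoxyphenyl camphanate
Conditions: camphanic chloride (1.1 equiv) of the handedness that favours (3S)-7, Et3N, DMAP (cat.), CH2Cl2, 0 °C to rt
Reagents that add atoms: camphanic chloride, O=C(Cl)C12CCC(C)(C(=O)O1)C2(C)C
Why: DMAP-catalysed O-acylation of a phenol; the ester caps the O–H, makes the styrene harder to oxidise, and puts an enantiopure, crystalline, base-labile group on the oxygen next to the carbon that becomes C3.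

Step 4
Reactants: 2 3,5-dimethoxy-4-(triisopropylsilyloxy)benzaldehyde; 5 4-bromo-2-ethenyl-6-methoxyphenyl camphanate
Product: 7 (2S,3S)-trans-2-[3,5-dimethoxy-4-(triisopropylsilyloxy)phenyl]-3-[5-bromo-2-(camphanoyloxy)-3-methoxyphenyl]oxetane, via triplet 1,4-biradical 6 (not isolated)
Conditions: hν (365 nm LED, Pyrex), 2 (2 equiv), 5 (0.05 M), PhCF3, argon, −20 °C; C3 epimers separated on Et3N-deactivated silica gel, then crystallisation
Reagents that add atoms: none
Why: Proposed new method: light of 365 nm is absorbed only by 2, whose n,π* triplet attacks the terminal CH2 of 5 through oxygen to give the triplet 1,4-biradical 6, benzylic at C2 and at C3, and after spin inversion radical recombination forms C2–C3 and so closes the four-membered ring (stepwise (2+2), O–CH2 first, C–C second). The closest known reactions are the racemic Paternò–Büchi reaction of aromatic aldehydes with styrenes and the auxiliary- or hydrogen-bond-directed diastereoselective variants with chiral glyoxylates, enamides and allylic alcohols, whereas absolute control from a group on the styrene ring has not been shown. Both stereocentres arise only in the recombination, when the former carbonyl oxygen is already an ether, so the controller is bound covalently to the styrene half: the camphanoyl ester, turned out of the plane of ring A by its two ortho neighbours, sits over one face of the planar C3 radical and should steer C2 to the other face, and because the C3 epimers are now diastereomers the (3S) isomer can be freed from its epimer whatever the bias. C2 should come out trans to ring A because the two aryl groups avoid each other in the closing biradical, and its configuration is erased in step 5 anyway. Regiochemistry (2,3- and not 2,4-diaryl) rests on the benzylic stabilisation of the C3 radical and on the non-polar solvent, which disfavours electron transfer. Energy transfer from triplet 2 to 5 costs photons but returns both partners, since the styrene triplet decays by twisting; dilute 5 and low temperature hold back its dimerisation, and both phenols are capped because a free O–H would quench the triplet.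

Step 5
Reactants: 7 (2S,3S)-trans-oxetane camphanate
Product: 11 4-[(2R,3S)-5-bromo-3-(hydroxymethyl)-7-methoxy-2,3-dihydro-1-benzofuran-2-yl]-2,6-dimethoxyphenol, via ring A phenol oxetane 8 (not isolated), via bisphenol oxetane 9 (not isolated), via para-quinone methide 10 (not isolated)
Conditions: K2CO3 (2 equiv), MeOH–THF 1:1, 0 °C to rt; then TBAF (1.2 equiv), 0 °C to rt; then AcOH to pH 5, rt
Reagents that add atoms: none
Why: Carbonate methanolysis of the aryl ester frees the ring A phenoxide first, fluoride desilylation then unmasks the para-phenoxide, whose 1,6-elimination (the quinone methide route known for para-hydroxybenzyl ethers, here helped by the ring strain of the oxetane) breaks C2–O to give 10 while methanol protonates the departing alkoxide and so blocks loss of formaldehyde, and the ring A phenoxide closes C2–O1 by 5-exo-trig oxa-1,6-addition anti to the CH2OH group on the untouched C3, a reversible addition that settles on the trans (2R,3S) isomer.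

Step 6
Reactants: 11 bromo-dihydrobenzofuran phenol alcohol
Product: 12 [(2R,3S)-2-(4-acetoxy-3,5-dimethoxyphenyl)-5-bromo-7-methoxy-2,3-dihydro-1-benzofuran-3-yl]methyl acetate
Conditions: Ac2O (4 equiv), pyridine, DMAP (cat.), CH2Cl2, 0 °C to rt
Reagents that add atoms: acetic anhydride, CC(=O)OC(C)=O
Why: Standard peracetylation masks the para-phenol, so that C2–O1 cannot reopen through the quinone methide in the hot basic Heck medium, and masks the primary alcohol, both as groups that leave together with those of 15 in step 10.

Step 7
Reactants: 13 3,5-dihydroxybenzaldehyde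
Product: 14 5-ethenylbenzene-1,3-diol
Conditions: MePPh3Br (3.6 equiv), KOtBu (3.5 equiv), THF, 0 °C to rt
Reagents that add atoms: methyltriphenylphosphonium bromide, C[P+](c1ccccc1)(c1ccccc1)c1ccccc1.[Br-]
Why: Wittig methylenation with enough ylide to deprotonate both phenols first; the meta-phenoxides are not conjugated with the aldehyde and leave it reactive.

Step 8
Reactants: 14 5-ethenylbenzene-1,3-diol
Product: 15 5-ethenylbenzene-1,3-diyl diacetate (3,5-diacetoxystyrene)
Conditions: Ac2O (3 equiv), pyridine, 0 °C to rt, directly on crude 14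
Reagents that add atoms: acetic anhydride, CC(=O)OC(C)=O
Why: Acetylation right after work-up turns the polymerisation-prone vinylresorcinol into a storable Heck partner.

Step 9
Reactants: 12 bromo-dihydrobenzofuran diacetate; 15 3,5-diacetoxystyrene
Product: 16 gnetucleistol F tetraacetate, 5-[(E)-2-{(2R,3S)-2-(4-acetoxy-3,5-dimethoxyphenyl)-3-(acetoxymethyl)-7-methoxy-2,3-dihydro-1-benzofuran-5-yl}ethenyl]benzene-1,3-diyl diacetate
Conditions: 15 (1.3 equiv), Pd2(dba)3 (2.5 mol %), [HP(t-Bu)3]BF4 (10 mol %), Cy2NMe (1.5 equiv), 1,4-dioxane, 80 °C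
Reagents that add atoms: none
Why: Mizoroki–Heck reaction in which the bulky electron-rich phosphine lets zerovalent palladium insert into the electron-rich C5–Br bond at moderate temperature, syn insertion at the terminal carbon of 15 and syn β-hydride elimination give the E-stilbene, and the hindered amine leaves the four acetates and both stereocentres untouched.

Step 10
Reactants: 16 gnetucleistol F tetraacetate
Product: 17 gnetucleistol F, (2R,3S), E
Conditions: K2CO3 (3 equiv), degassed MeOH, argon, 0 °C to rt; then AcOH to pH 6
Reagents that add atoms: none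
Why: Carbonate-mediated transesterification removes the three aryl acetates and the primary acetate at or below room temperature, where C2–O1 does not reopen, so both stereocentres and the E-alkene are kept, and air is excluded because polyphenolates oxidise easily.

Compound list
1 | syringaldehyde (4-hydroxy-3,5-dimethoxybenzaldehyde) | COc1cc(C=O)cc(OC)c1O | starting material
2 | 3,5-dimethoxy-4-(triisopropylsilyloxy)benzaldehyde | COc1cc(C=O)cc(OC)c1O[Si](C(C)C)(C(C)C)C(C)C | intermediate
3 | 5-bromo-2-hydroxy-3-methoxybenzaldehyde | COc1cc(Br)cc(C=O)c1O | starting material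
4 | 4-bromo-2-ethenyl-6-methoxyphenol | C=Cc1cc(Br)cc(OC)c1O | intermediate
5 | 4-bromo-2-ethenyl-6-methoxyphenyl 4,7,7-trimethyl-3-oxo-2-oxabicyclo[2.2.1]heptane-1-carboxylate (camphanate; camphanoyl configuration not encoded in any SMILES) | C=Cc1cc(Br)cc(OC)c1OC(=O)C12CCC(C)(C(=O)O1)C2(C)C | intermediate
6 | triplet 1,4-biradical, syringyl-CH(•)–O–CH2–CH(•)–ring A, protecting groups as in 7 | COc1cc([CH]OC[CH]c2cc(Br)cc(OC)c2OC(=O)C23CCC(C)(C(=O)O2)C3(C)C)cc(OC)c1O[Si](C(C)C)(C(C)C)C(C)C | intermediate
7 | 4-bromo-2-{(2S,3S)-2-[3,5-dimethoxy-4-(triisopropylsilyloxy)phenyl]oxetan-3-yl}-6-methoxyphenyl camphanate (trans-oxetane) | COc1cc([C@H]2OC[C@@H]2c2cc(Br)cc(OC)c2OC(=O)C23CCC(C)(C(=O)O2)C3(C)C)cc(OC)c1O[Si](C(C)C)(C(C)C)C(C)C | intermediate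
8 | 4-bromo-2-{(2S,3S)-2-[3,5-dimethoxy-4-(triisopropylsilyloxy)phenyl]oxetan-3-yl}-6-methoxyphenol | COc1cc([C@H]2OC[C@@H]2c2cc(Br)cc(OC)c2O)cc(OC)c1O[Si](C(C)C)(C(C)C)C(C)C | intermediate
9 | 4-[(2S,3S)-3-(5-bromo-2-hydroxy-3-methoxyphenyl)oxetan-2-yl]-2,6-dimethoxyphenol | COc1cc([C@H]2OC[C@@H]2c2cc(Br)cc(OC)c2O)cc(OC)c1O | intermediate
10 | 4-[(2S)-2-(5-bromo-2-hydroxy-3-methoxyphenyl)-3-hydroxypropylidene]-2,6-dimethoxycyclohexa-2,5-dien-1-one | COC1=CC(=C[C@H](CO)c2cc(Br)cc(OC)c2O)C=C(OC)C1=O | intermediate
11 | 4-[(2R,3S)-5-bromo-3-(hydroxymethyl)-7-methoxy-2,3-dihydro-1-benzofuran-2-yl]-2,6-dimethoxyphenol | COc1cc([C@@H]2Oc3c(OC)cc(Br)cc3[C@H]2CO)cc(OC)c1O | intermediate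
12 | [(2R,3S)-2-(4-acetoxy-3,5-dimethoxyphenyl)-5-bromo-7-methoxy-2,3-dihydro-1-benzofuran-3-yl]methyl acetate | COc1cc([C@@H]2Oc3c(OC)cc(Br)cc3[C@H]2COC(C)=O)cc(OC)c1OC(C)=O | intermediate
13 | 3,5-dihydroxybenzaldehyde | O=Cc1cc(O)cc(O)c1 | starting material
14 | 5-ethenylbenzene-1,3-diol | C=Cc1cc(O)cc(O)c1 | intermediate
15 | 5-ethenylbenzene-1,3-diyl diacetate | C=Cc1cc(OC(C)=O)cc(OC(C)=O)c1 | intermediate
16 | gnetucleistol F tetraacetate, (2R,3S), E | COc1cc([C@@H]2Oc3c(OC)cc(/C=C/c4cc(OC(C)=O)cc(OC(C)=O)c4)cc3[C@H]2COC(C)=O)cc(OC)c1OC(C)=O | intermediate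
17 | gnetucleistol F, (2R,3S), E | COc1cc([C@@H]2Oc3c(OC)cc(/C=C/c4cc(O)cc(O)c4)cc3[C@H]2CO)cc(OC)c1O | target

Total step count: 10. Longest linear sequence: 7 (steps 2, 3, 4, 5, 6, 9, 10).

Steps most likely to fail

1. Step 4.
- **What may go wrong:** Exergonic triplet energy transfer from the excited aldehyde to the styrene may outrun attack of the carbonyl oxygen on CH2. Conversion would then stall while the styrene dimerises or polymerises and the aldehyde is consumed by hydrogen abstraction. The facial bias of the auxiliary may also be small, and the separation of the C3 epimers laborious.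
- **Fallback (known chemistry, no light):** It sets out from 4 and 2 and comes back at 11.
  - Silylation of 4 (TBSCl, imidazole) gives tert-butyl(4-bromo-2-ethenyl-6-methoxyphenoxy)dimethylsilane F1.
  - Hydroboration with 9-BBN and oxidation with NaBO3·4H2O gives 2-[5-bromo-2-(tert-butyldimethylsilyloxy)-3-methoxyphenyl]ethanol F2.
  - TEMPO/PhI(OAc)2 in aqueous MeCN gives [5-bromo-2-(tert-butyldimethylsilyloxy)-3-methoxyphenyl]acetic acid F3.
  - Activation with pivaloyl chloride and acylation of (R)-4-benzyl-2-oxazolidinone (Et3N, LiCl) gives the (R)-4-benzyl-3-(arylacetyl)oxazolidin-2-one F4.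
  - An Evans syn-aldol reaction (Bu2BOTf, i-Pr2NEt, CH2Cl2, −78 °C, then 2) sets the α-carbon, the later C3, under auxiliary control and gives the (2R,3R)-syn-aldol imide F5.
  - LiBH4 releases the auxiliary and gives the (1R,2S)-1,2-diarylpropane-1,3-diol F6.
  - TBAF frees both phenols to the (1R,2S)-bisphenol diol F7.
  - Catalytic p-TsOH in CH2Cl2 ionises the para-hydroxybenzylic alcohol and lets the ring A phenol close the trans-dihydrofuran 11.

2. Step 5.
- **What may go wrong:** The ring-opened intermediate may lose formaldehyde by retro-aldol cleavage of the C3–CH2 bond. Methanol may add to C2 faster than O1 does. The opening may also be slow enough for the phenoxide to attack CH2 instead of C2.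
- **Fallback:** It sets out from 8, isolated by stopping step 5 after the carbonate stage, and comes back at 11.
  - With the para oxygen still silylated, no quinone methide can form.
  - Catalytic Sc(OTf)3 in CH2Cl2 at −40 °C activates the oxetane oxygen, and the ring A phenol opens the benzylic C2–O bond from the rear. This is a Lewis-acid-catalysed intramolecular oxetane opening by a phenol.
  - Inversion at C2 of the trans-oxetane leads again to the trans product, the O-triisopropylsilyl ether of 11 F8, which TBAF in THF converts into 11.

3. Step 9.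
- **What may go wrong:** Oxidative addition into the electron-rich aryl bromide may be sluggish. Arylation at the internal alkene carbon and thermal polymerisation of the styrene may take over.
- **Fallback:** It sets out from 15 and 12 and comes back at 16.
  - Cross-metathesis of 15 with vinylboronic acid pinacol ester (second-generation Grubbs catalyst, CH2Cl2, 40 °C) gives (E)-2-(3,5-diacetoxyphenyl)ethenylboronic acid pinacol ester F9.
  - The alkene geometry of F9 is fixed before the coupling. Suzuki–Miyaura coupling with 12 (Pd(dppf)Cl2, K3PO4, 1,4-dioxane, 70 °C) gives 16.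
  - Partial loss of acetate there is harmless, because step 10 removes all of them.

Further compounds
F1 | step 4 | tert-butyl(4-bromo-2-ethenyl-6-methoxyphenoxy)dimethylsilane | C=Cc1cc(Br)cc(OC)c1O[Si](C)(C)C(C)(C)C
F2 | step 4 | 2-[5-bromo-2-(tert-butyldimethylsilyloxy)-3-methoxyphenyl]ethanol | OCCc1cc(Br)cc(OC)c1O[Si](C)(C)C(C)(C)C
F3 | step 4 | [5-bromo-2-(tert-butyldimethylsilyloxy)-3-methoxyphenyl]acetic acid | OC(=O)Cc1cc(Br)cc(OC)c1O[Si](C)(C)C(C)(C)C
F4 | step 4 | (R)-4-benzyl-3-(arylacetyl)oxazolidin-2-one | O=C1OC[C@@H](Cc2ccccc2)N1C(=O)Cc1cc(Br)cc(OC)c1O[Si](C)(C)C(C)(C)C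
F5 | step 4 | (2R,3R)-syn-aldol imide | O=C1OC[C@@H](Cc2ccccc2)N1C(=O)[C@H](c1cc(Br)cc(OC)c1O[Si](C)(C)C(C)(C)C)[C@@H](O)c1cc(OC)c(O[Si](C(C)C)(C(C)C)C(C)C)c(OC)c1
F6 | step 4 | (1R,2S)-1,2-diarylpropane-1,3-diol | OC[C@H](c1cc(Br)cc(OC)c1O[Si](C)(C)C(C)(C)C)[C@@H](O)c1cc(OC)c(O[Si](C(C)C)(C(C)C)C(C)C)c(OC)c1
F7 | step 4 | (1R,2S)-bisphenol diol | OC[C@H](c1cc(Br)cc(OC)c1O)[C@@H](O)c1cc(OC)c(O)c(OC)c1
F8 | step 5 | O-triisopropylsilyl ether of 11 | COc1cc([C@@H]2Oc3c(OC)cc(Br)cc3[C@H]2CO)cc(OC)c1O[Si](C(C)C)(C(C)C)C(C)C
F9 | step 9 | (E)-2-(3,5-diacetoxyphenyl)ethenylboronic acid pinacol ester | CC(=O)Oc1cc(/C=C/B2OC(C)(C)C(C)(C)O2)cc(OC(C)=O)c1
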